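**Retrosynthetic overview**

1. Daucane numbering is used for all intermediates: C-1 methyl-bearing fusion carbon, C-2/C-3 ring CH2, C-4 isopropyl carbinol, C-5 fusion CH, C-6 ester carbon, C-7 CH2, C-8/C-9 oxirane carbons, C-10 CH2. The plan rests on C-4, a tertiary carbinol of the five-membered ring (C-1 to C-5) whose ring neighbour C-3 is a CH2 and which stands 1,3 to the C-6 oxygen across C-5.
2. Late stage: the oxirane comes from the C-8=C-9 alkene (peracid, anti to the C-1 methyl and the C-6 ester), the ester from the 4,6-diol, and the diol from its 6-MOM ether.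
3. Key disconnection C-3–C-4: a cycloheptene with a 2-iodoethyl group on C-1, a trans isobutyryl group on C-5 and a cis C-6 OMOM group closes the cyclopentanol by SmI2 Barbier reaction, with the C-6 oxygen as chelating anchor.
4. The iodo ketone is traced to a cycloheptadienyl isopropyl ketone (C-1=C-5 enone) by conjugate vinylation anti to the C-6 OMOM group, face-selective protonation at C-5, hydroboration and iodination; the enone comes from an (R)-2-bromodienol.
5. Ring order: the seven-membered ring first (Birch reduction of p-xylene, dibromocarbene addition, silver-promoted ring expansion, lipase resolution at C-6), the five-membered ring in the key step, the oxirane last.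

Key step: step 11

Assumption: 4-[(tert-butyldimethylsilyl)oxy]benzoic acid is taken as a purchased material, and the silver-promoted acetolysis is taken to deliver acetate to the secondary terminus of the allyl cation, as expected from the greater stability of the tetrasubstituted bromoalkene.

**Route**

Step 1
Reactants: 1 p-xylene
Product: 2 1,4-dimethylcyclohexa-1,4-diene
Conditions: Li, NH3(l), EtOH, Et2O, −78 → −33 °C
Reagents that add atoms: none
Why: Birch reduction of a 1,4-dialkylbenzene stops at the unconjugated 2,5-dihydro stage with both methyl groups on the double bonds, because the radical anion is protonated at the unsubstituted ring positions.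

Step 2
Reactants: 2 1,4-dimethylcyclohexa-1,4-diene; 3 bromoform
Product: 4 racemic cis-fused 7,7-dibromo-1,4-dimethylbicyclo[4.1.0]hept-3-ene
Conditions: KOt-Bu, pentane, −10 °C → rt (2 in excess)
Reagents that add atoms: bromoform (3), BrC(Br)Br
Why: Dibromocarbene, formed from bromoform by α-elimination, adds stereospecifically to one of the two equivalent trisubstituted alkenes (dihalocarbene cyclopropanation), the excess of diene holding back the bis-adduct; the cis-fused adduct is racemic.

Step 3
Reactants: 4 racemic 7,7-dibromo-1,4-dimethylbicyclo[4.1.0]hept-3-ene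
Product: 5 racemic 2-bromo-3,6-dimethylcyclohepta-2,5-dien-1-yl acetate
Conditions: AgOAc (1.5 equiv), AcOH, 40 °C, dark
Reagents that add atoms: silver acetate, CC(=O)[O-].[Ag+]
Why: Silver-assisted loss of the endo bromide is concerted with disrotatory opening of the cyclopropane (electrocyclic ring expansion of a ring-fused gem-dibromocyclopropane), and the 2-bromoallyl cation is expected to take up acetate at its secondary terminus, which leaves the tetrasubstituted bromoalkene; the product is racemic.

Step 4
Reactants: 5 racemic 2-bromo-3,6-dimethylcyclohepta-2,5-dien-1-yl acetate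
Product: 6 (1R)-2-bromo-3,6-dimethylcyclohepta-2,5-dien-1-ol
Conditions: Burkholderia cepacia lipase (Amano PS), phosphate buffer pH 7/MTBE, 30 °C, stopped near 45% conversion; chromatography
Reagents that add atoms: none
Why: Lipase-catalysed hydrolytic kinetic resolution: the (R)-acetate, with the bromoalkenyl carbon as large and the ring CH2 as medium substituent, is the fast enantiomer by Kazlauskas' rule, so stopping before half conversion should give the (R)-alcohol and fix C-6, the untouched (S)-acetate being removed by chromatography.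

Step 5
Reactants: 6 (1R)-2-bromo-3,6-dimethylcyclohepta-2,5-dien-1-ol
Product: 7 (7R)-1-bromo-7-(methoxymethoxy)-2,5-dimethylcyclohepta-1,4-diene
Conditions: MOMCl, i-Pr2NEt, CH2Cl2, 0 °C → rt
Reagents that add atoms: chloromethyl methyl ether, COCCl
Why: Alkylation of the allylic alcohol with an alkoxymethyl chloride under amine base (MOM ether formation) does not touch the stereocentre.

Step 6
Reactants: 7 (7R)-1-bromo-7-(methoxymethoxy)-2,5-dimethylcyclohepta-1,4-diene; 8 2-methylpropanal
Product: 10 1-[(7R)-7-(methoxymethoxy)-2,5-dimethylcyclohepta-1,4-dien-1-yl]-2-methylpropan-1-ol (both carbinol epimers), via alkenyllithium 9 (not isolated)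
Conditions: t-BuLi (2.1 equiv), THF, −78 °C; then 8, −78 → −40 °C; then H2O
Reagents that add atoms: 2-methylpropanal (8), CC(C)C=O; tert-butyllithium (lithium of 9 only), [Li]C(C)(C)C
Why: Bromine–lithium exchange on the vinyl bromide is faster than any deprotonation at −78 °C, and the alkenyllithium, held by the neighbouring MOM oxygens, adds 1,2 to the aldehyde; the new carbinol centre forms as a mixture that the next step erases.

Step 7
Reactants: 10 1-[(7R)-7-(methoxymethoxy)-2,5-dimethylcyclohepta-1,4-dien-1-yl]-2-methylpropan-1-ol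
Product: 11 1-[(7R)-7-(methoxymethoxy)-2,5-dimethylcyclohepta-1,4-dien-1-yl]-2-methylpropan-1-one
Conditions: Dess–Martin periodinane, CH2Cl2, 0 °C → rt
Reagents that add atoms: none
Why: Dess–Martin oxidation turns the allylic carbinol into the enone under neutral conditions that leave the skipped diene, the MOM ether and C-6 untouched.

Step 8
Reactants: 11 1-[(7R)-7-(methoxymethoxy)-2,5-dimethylcyclohepta-1,4-dien-1-yl]-2-methylpropan-1-one; 12 vinylmagnesium bromide
Product: 14 1-[(1S,2S,7R)-2-ethenyl-7-(methoxymethoxy)-2,5-dimethylcyclohept-4-en-1-yl]-2-methylpropan-1-one, via silyl enol ether 13 (not isolated)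
Conditions: 12 (2 equiv, added slowly), CuBr·SMe2 (20 mol%), Me3SiCl (3 equiv), THF, −78 → −40 °C; then 1 M HCl, THF, 0 °C
Reagents that add atoms: vinylmagnesium bromide (12), C=C[Mg]Br; chlorotrimethylsilane (silyl group of 13 only), C[Si](C)(C)Cl
Why: Copper-catalysed, Me3SiCl-accelerated conjugate addition of the vinyl Grignard reagent builds the quaternary C-1 with the vinyl group entering anti to the C-6 OMOM group, which allylic strain against the C-5 acyl group holds pseudoaxial, and acid hydrolysis of the silyl enol ether then protonates C-5 on the face away from that OMOM group, placing the acyl group cis to OMOM and trans to the vinyl group.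

Step 9
Reactants: 14 1-[(1S,2S,7R)-2-ethenyl-7-(methoxymethoxy)-2,5-dimethylcyclohept-4-en-1-yl]-2-methylpropan-1-one
Product: 16 1-[(1S,2S,7R)-2-(2-hydroxyethyl)-7-(methoxymethoxy)-2,5-dimethylcyclohept-4-en-1-yl]-2-methylpropan-1-one, via alkylborane 15 (not isolated)
Conditions: 9-BBN (1.3 equiv), THF, 0 °C → rt; then NaBO3·4H2O, THF/H2O, rt
Reagents that add atoms: sodium perborate (hydroxyl oxygen), [Na+].[Na+].O[B-]1(O)OO[B-](O)(O)OO1; 9-borabicyclo[3.3.1]nonane (boron and bicyclic residue of 15 only), B1C2CCCC1CCC2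
Why: Hydroboration with 9-BBN is anti-Markovnikov and selective for the monosubstituted vinyl group over the trisubstituted ring alkene and the hindered ketone, and perborate oxidation of the C–B bond is mild enough to leave the β-alkoxy ketone and its C-5 centre alone.

Step 10
Reactants: 16 1-[(1S,2S,7R)-2-(2-hydroxyethyl)-7-(methoxymethoxy)-2,5-dimethylcyclohept-4-en-1-yl]-2-methylpropan-1-one
Product: 17 1-[(1S,2S,7R)-2-(2-iodoethyl)-7-(methoxymethoxy)-2,5-dimethylcyclohept-4-en-1-yl]-2-methylpropan-1-one
Conditions: I2, PPh3, imidazole, CH2Cl2, 0 °C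
Reagents that add atoms: iodine, II
Why: Iodination with PPh3/I2/imidazole (Appel-type, Garegg–Samuelsson conditions) is an SN2 displacement at an unhindered primary carbon, the quaternary centre being two atoms away, and the nearly neutral medium spares the epimerisable C-5.

Step 11
Reactants: 17 1-[(1S,2S,7R)-2-(2-iodoethyl)-7-(methoxymethoxy)-2,5-dimethylcyclohept-4-en-1-yl]-2-methylpropan-1-one
Product: 18 (3R,3aS,4R,8aR)-4-(methoxymethoxy)-6,8a-dimethyl-3-(propan-2-yl)-1,2,3,3a,4,5,8,8a-octahydroazulen-3-ol (dauc-8-ene-4,6-diol 6-MOM ether)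
Conditions: SmI2 (2.5 equiv, 0.1 M), NiI2 (2 mol%), THF, 0 °C → rt
Reagents that add atoms: none
Why: Divalent samarium, with NiI2 as electron-transfer catalyst, reduces the primary C–I bond by two electrons to an alkylsamarium of trivalent samarium, which adds to the isopropyl ketone, forms C-3–C-4 and gives the tertiary alcohol on work-up. The closest known reaction type is the SmI2-mediated intramolecular Barbier cyclisation of ω-iodoalkyl ketones to cyclopentanols. The five-membered ring (C-1 to C-5) closes in the 5-exo-trig mode, and as the iodoethyl and acyl groups already stand trans on the cycloheptene the ring fusion comes out trans. The new stereocentre C-4 is under substrate control: trivalent samarium bridges the carbonyl oxygen and the oxygens of the cis C-6 OMOM group, which turns the carbonyl oxygen towards C-6 and the isopropyl group towards H-5, so that C-3 bonds to the face that leaves the hydroxyl cis to C-6 (4R). The step needs the iodide to be reduced ahead of the ketone and the carbon–samarium bond to form before the transient radical can add 5-exo to C-9 of the ring alkene; nickel catalysis, the absence of HMPA (which keeps the dialkyl ketone unreduced and the chelate intact) and the low basicity of the organosamarium, which spares the β-alkoxy ketone from elimination and from epimerisation at C-5, should secure this.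

Step 12
Reactants: 18 (3R,3aS,4R,8aR)-4-(methoxymethoxy)-6,8a-dimethyl-3-(propan-2-yl)-1,2,3,3a,4,5,8,8a-octahydroazulen-3-ol
Product: 19 (3R,3aS,4R,8aR)-6,8a-dimethyl-3-(propan-2-yl)-1,2,3,3a,4,5,8,8a-octahydroazulene-3,4-diol
Conditions: ZnBr2, n-PrSH, CH2Cl2, 0 °C → rt
Reagents that add atoms: none
Why: Lewis-acid activation of the MOM ether by ZnBr2 with a thiol as trap cleaves the acetal without protic acid, so that the tertiary C-4 alcohol is not ionised and the methoxymethyl cation is intercepted by sulfur before it can bridge O-4 and O-6 as a cyclic formal.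

Step 13
Reactants: 19 (3R,3aS,4R,8aR)-6,8a-dimethyl-3-(propan-2-yl)-1,2,3,3a,4,5,8,8a-octahydroazulene-3,4-diol; 20 4-[(tert-butyldimethylsilyl)oxy]benzoic acid
Product: 21 (3R,3aS,4R,8aR)-3-hydroxy-6,8a-dimethyl-3-(propan-2-yl)-1,2,3,3a,4,5,8,8a-octahydroazulen-4-yl 4-[(tert-butyldimethylsilyl)oxy]benzoate
Conditions: EDC·HCl, 4-(dimethylamino)pyridine (DMAP), CH2Cl2, rt
Reagents that add atoms: 4-[(tert-butyldimethylsilyl)oxy]benzoic acid (20), CC(C)(C)[Si](C)(C)Oc1ccc(cc1)C(O)=O
Why: Carbodiimide esterification with DMAP catalysis (Steglich) acylates the secondary C-6 hydroxyl, while the tertiary C-4 hydroxyl is too hindered to compete.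

Step 14
Reactants: 21 (3R,3aS,4R,8aR)-3-hydroxy-6,8a-dimethyl-3-(propan-2-yl)-1,2,3,3a,4,5,8,8a-octahydroazulen-4-yl 4-[(tert-butyldimethylsilyl)oxy]benzoate
Product: 22 (1R,4R,5S,6R,8R,9S)-8,9-epoxy-4-hydroxydaucan-6-yl 4-[(tert-butyldimethylsilyl)oxy]benzoate (oxirane oxygen trans to the C-1 methyl and the C-6 ester)
Conditions: mCPBA, NaHCO3, CH2Cl2, 0 °C
Reagents that add atoms: 3-chloroperbenzoic acid, OOC(=O)c1cccc(Cl)c1
Why: Peracid epoxidation (Prilezhaev) of the trisubstituted C-8=C-9 alkene should come from the face opposite to the axial C-1 methyl and C-6 aroyloxy groups, which sets C-8 (R) and C-9 (S), and the bicarbonate buffer protects the oxirane from acid-promoted opening by the C-4 hydroxyl.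

Step 15
Reactants: 22 (1R,4R,5S,6R,8R,9S)-8,9-epoxy-4-hydroxydaucan-6-yl 4-[(tert-butyldimethylsilyl)oxy]benzoate
Product: 23 (1R,4R,5S,6R,8R,9S)-8,9-epoxy-4-hydroxydaucan-6-yl 4-hydroxybenzoate (CNP0163817.3)
Conditions: Bu4NF, AcOH, THF, 0 °C
Reagents that add atoms: none
Why: Fluoride cleaves the aryl silyl ether much faster than it attacks the ester or the oxirane, and acetic acid buffers the phenoxide that is released (desilylation).

**Compound list**

1 | p-xylene (1,4-dimethylbenzene) | Cc1ccc(C)cc1 | starting material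
2 | 1,4-dimethylcyclohexa-1,4-diene | CC1=CCC(C)=CC1 | intermediate
3 | bromoform | BrC(Br)Br | starting material
4 | racemic cis-fused 7,7-dibromo-1,4-dimethylbicyclo[4.1.0]hept-3-ene (one enantiomer drawn) | CC1=CC[C@]2(C)[C@H](C1)C2(Br)Br | intermediate
5 | racemic 2-bromo-3,6-dimethylcyclohepta-2,5-dien-1-yl acetate | CC(=O)OC1CC(C)=CCC(C)=C1Br | intermediate
6 | (1R)-2-bromo-3,6-dimethylcyclohepta-2,5-dien-1-ol | O[C@@H]1CC(C)=CCC(C)=C1Br | intermediate
7 | (7R)-1-bromo-7-(methoxymethoxy)-2,5-dimethylcyclohepta-1,4-diene | COCO[C@@H]1CC(C)=CCC(C)=C1Br | intermediate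
8 | 2-methylpropanal | CC(C)C=O | starting material
9 | [(7R)-7-(methoxymethoxy)-2,5-dimethylcyclohepta-1,4-dien-1-yl]lithium | COCO[C@@H]1CC(C)=CCC(C)=C1[Li] | intermediate (not isolated)
10 | 1-[(7R)-7-(methoxymethoxy)-2,5-dimethylcyclohepta-1,4-dien-1-yl]-2-methylpropan-1-ol (both carbinol epimers) | COCO[C@@H]1CC(C)=CCC(C)=C1C(O)C(C)C | intermediate
11 | 1-[(7R)-7-(methoxymethoxy)-2,5-dimethylcyclohepta-1,4-dien-1-yl]-2-methylpropan-1-one | COCO[C@@H]1CC(C)=CCC(C)=C1C(=O)C(C)C | intermediate
12 | vinylmagnesium bromide | C=C[Mg]Br | starting material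
13 | ({1-[(2S,7R)-2-ethenyl-7-(methoxymethoxy)-2,5-dimethylcyclohept-4-en-1-ylidene]-2-methylpropyl}oxy)trimethylsilane (enol ether geometry left open) | CC(C)C(O[Si](C)(C)C)=C1[C@H](OCOC)CC(C)=CC[C@@]1(C)C=C | intermediate (not isolated)
14 | 1-[(1S,2S,7R)-2-ethenyl-7-(methoxymethoxy)-2,5-dimethylcyclohept-4-en-1-yl]-2-methylpropan-1-one | CC(C)C(=O)[C@@H]1[C@H](OCOC)CC(C)=CC[C@@]1(C)C=C | intermediate
15 | 1-[(1S,2R,7R)-2-[2-(9-borabicyclo[3.3.1]nonan-9-yl)ethyl]-7-(methoxymethoxy)-2,5-dimethylcyclohept-4-en-1-yl]-2-methylpropan-1-one (same spatial arrangement as 14) | CC(C)C(=O)[C@@H]1[C@H](OCOC)CC(C)=CC[C@@]1(C)CCB1C2CCCC1CCC2 | intermediate (not isolated)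
16 | 1-[(1S,2S,7R)-2-(2-hydroxyethyl)-7-(methoxymethoxy)-2,5-dimethylcyclohept-4-en-1-yl]-2-methylpropan-1-one | CC(C)C(=O)[C@@H]1[C@H](OCOC)CC(C)=CC[C@@]1(C)CCO | intermediate
17 | 1-[(1S,2S,7R)-2-(2-iodoethyl)-7-(methoxymethoxy)-2,5-dimethylcyclohept-4-en-1-yl]-2-methylpropan-1-one | CC(C)C(=O)[C@@H]1[C@H](OCOC)CC(C)=CC[C@@]1(C)CCI | intermediate
18 | (3R,3aS,4R,8aR)-4-(methoxymethoxy)-6,8a-dimethyl-3-(propan-2-yl)-1,2,3,3a,4,5,8,8a-octahydroazulen-3-ol | CC(C)[C@]1(O)CC[C@]2(C)CC=C(C)C[C@@H](OCOC)[C@H]21 | intermediate
19 | (3R,3aS,4R,8aR)-6,8a-dimethyl-3-(propan-2-yl)-1,2,3,3a,4,5,8,8a-octahydroazulene-3,4-diol | CC(C)[C@]1(O)CC[C@]2(C)CC=C(C)C[C@@H](O)[C@H]21 | intermediate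
20 | 4-[(tert-butyldimethylsilyl)oxy]benzoic acid | CC(C)(C)[Si](C)(C)Oc1ccc(cc1)C(O)=O | starting material
21 | (3R,3aS,4R,8aR)-3-hydroxy-6,8a-dimethyl-3-(propan-2-yl)-1,2,3,3a,4,5,8,8a-octahydroazulen-4-yl 4-[(tert-butyldimethylsilyl)oxy]benzoate | CC(C)[C@]1(O)CC[C@]2(C)CC=C(C)C[C@@H](OC(=O)c3ccc(O[Si](C)(C)C(C)(C)C)cc3)[C@H]21 | intermediate
22 | (1R,4R,5S,6R,8R,9S)-8,9-epoxy-4-hydroxydaucan-6-yl 4-[(tert-butyldimethylsilyl)oxy]benzoate | CC(C)[C@]1(O)CC[C@]2(C)C[C@@H]3O[C@]3(C)C[C@@H](OC(=O)c3ccc(O[Si](C)(C)C(C)(C)C)cc3)[C@H]21 | intermediate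
23 | (1R,4R,5S,6R,8R,9S)-8,9-epoxy-4-hydroxydaucan-6-yl 4-hydroxybenzoate (CNP0163817.3) | CC(C)[C@]1(O)CC[C@]2(C)C[C@@H]3O[C@]3(C)C[C@@H](OC(=O)c3ccc(O)cc3)[C@H]21 | target

**Step count and risks**

Total step count: 15. Longest linear sequence: 15 steps, from 1 to 23; there is no convergent branch.

Steps most likely to fail, riskiest first:

Step 8 (conjugate vinylation). The tetrasubstituted enone, twisted out of conjugation, may take up the vinyl group only slowly. The Grignard reagent may instead remove a proton from the doubly allylic C-10. The facial selectivity of the addition or of the C-5 protonation may also be low. The fallback moves the conjugate addition to a more electrophilic, planar acceptor and attaches the isopropyl group afterwards. It sets out from 7: the alkenyllithium 9 is quenched with DMF to give (7R)-7-(methoxymethoxy)-2,5-dimethylcyclohepta-1,4-diene-1-carbaldehyde F1. Copper-catalysed addition of 12 with Me3SiCl gives {[(2S,7R)-2-ethenyl-7-(methoxymethoxy)-2,5-dimethylcyclohept-4-en-1-ylidene]methoxy}trimethylsilane F2. Dilute acid hydrolyses F2, with protonation anti to the OMOM group, to (1S,2S,7R)-2-ethenyl-7-(methoxymethoxy)-2,5-dimethylcyclohept-4-ene-1-carbaldehyde F3. Addition of i-PrMgCl in the presence of CeCl3 gives 1-[(1R,2S,7R)-2-ethenyl-7-(methoxymethoxy)-2,5-dimethylcyclohept-4-en-1-yl]-2-methylpropan-1-ol F4, and Dess–Martin oxidation of F4 comes back to the route at 14.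

Step 11 (SmI2 Barbier closure). Electron transfer to the ketone may outrun reduction of the iodide and lead to loss of the β-alkoxy group. The iodide may simply be reduced to C–H. The transient primary radical may add 5-exo to C-9 before it is reduced further. The fallback replaces the one-electron Barbier activation by a preformed two-electron carbanion. It sets out from 17: iodine–lithium exchange with t-BuLi (2.2 equiv, Et2O/pentane, −100 °C) gives 1-[(1S,2R,7R)-2-(2-lithioethyl)-7-(methoxymethoxy)-2,5-dimethylcyclohept-4-en-1-yl]-2-methylpropan-1-one F5. F5 should add to the neighbouring ketone under lithium chelation by the C-6 OMOM group faster than t-BuLi attacks the carbonyl, and aqueous quench comes back to the route at 18.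

Step 3 (silver-promoted ring expansion). Acetate may bond to the tertiary terminus of the allyl cation, or the cation may lose a proton from the doubly allylic CH2 and drain into a cycloheptatriene. The fallback lets both regioisomers converge on one ketone and sets C-6 by reagent-controlled reduction instead of resolution. It sets out from 4: AgClO4 and NaHCO3 in aqueous acetone give racemic 2-bromo-3,6-dimethylcyclohepta-2,5-dien-1-ol F6 together with racemic 2-bromo-1,5-dimethylcyclohepta-2,5-dien-1-ol F7. Pyridinium chlorochromate (C5H5NH[CrO3Cl]) oxidises F6 directly and F7 with 1,3-transposition (Babler–Dauben) to the same 2-bromo-3,6-dimethylcyclohepta-2,5-dien-1-one F8, which is kept cold and free of base because it can lose HBr towards a tropone. Reduction of F8 with catecholborane and (3aS)-1-methyl-3,3-diphenyltetrahydro-1H,3H-pyrrolo[1,2-c][1,3,2]oxazaborole (Corey–Bakshi–Shibata reduction, bromoalkenyl side as the large group) comes back to the route at 6, so that steps 3 and 4 are both replaced.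

**Further compounds**

F1 | step 8 | (7R)-7-(methoxymethoxy)-2,5-dimethylcyclohepta-1,4-diene-1-carbaldehyde | COCO[C@@H]1CC(C)=CCC(C)=C1C=O
F2 | step 8 | {[(2S,7R)-2-ethenyl-7-(methoxymethoxy)-2,5-dimethylcyclohept-4-en-1-ylidene]methoxy}trimethylsilane | C[Si](C)(C)OC=C1[C@H](OCOC)CC(C)=CC[C@@]1(C)C=C
F3 | step 8 | (1S,2S,7R)-2-ethenyl-7-(methoxymethoxy)-2,5-dimethylcyclohept-4-ene-1-carbaldehyde | O=C[C@@H]1[C@H](OCOC)CC(C)=CC[C@@]1(C)C=C
F4 | step 8 | 1-[(1R,2S,7R)-2-ethenyl-7-(methoxymethoxy)-2,5-dimethylcyclohept-4-en-1-yl]-2-methylpropan-1-ol (carbinol epimers) | CC(C)C(O)[C@@H]1[C@H](OCOC)CC(C)=CC[C@@]1(C)C=C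
F5 | step 11 | 1-[(1S,2R,7R)-2-(2-lithioethyl)-7-(methoxymethoxy)-2,5-dimethylcyclohept-4-en-1-yl]-2-methylpropan-1-one | CC(C)C(=O)[C@@H]1[C@H](OCOC)CC(C)=CC[C@@]1(C)CC[Li]
F6 | step 3 | racemic 2-bromo-3,6-dimethylcyclohepta-2,5-dien-1-ol | OC1CC(C)=CCC(C)=C1Br
F7 | step 3 | racemic 2-bromo-1,5-dimethylcyclohepta-2,5-dien-1-ol | CC1(O)CC=C(C)CC=C1Br
F8 | step 3 | 2-bromo-3,6-dimethylcyclohepta-2,5-dien-1-one | O=C1CC(C)=CCC(C)=C1Br
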